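The α-methylene-γ-butyrolactone (ring O–C6–C7–C11–C12, germacrane numbering) is cut into carbon dioxide and a C6–C7–C11 three-carbon unit: its O–C12(=O) fragment is CO2 itself, C11 is a latent vinyl nucleophile and C6 an electrophile. In one operation, copper-catalysed carboxylation of a C11 alkenylboronate joins C11 to CO2 and the resulting carboxylate displaces a C6 mesylate with inversion, closing the trans-fused lactone. The open-chain precursor comes from an L-tartrate-derived allene by borylative allene–aldehyde coupling; ring-closing metathesis at C4=C5 then forms the ten-membered ring, and the angelates and the C14 acid are unveiled last.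

Key step: step 10

Remark: carbons carry germacrane numbers (C6 lactone carbinol, C7 ring-fusion CH, C8/C9 acyloxy carbons, C11=C13 methylene unit, C12 lactone carbonyl, C14 carboxyl). TMSE = 2-(trimethylsilyl)ethyl, Bpin = 4,4,5,5-tetramethyl-1,3,2-dioxaborolan-2-yl.

Assumption: in step 8 the chiral copper catalyst, not the dioxolane, fixes the face of attack at C7; the ligand antipode named is taken to be the matched one.

Step 1
Reactants: 1 dimethyl (4R,5R)-2,2-dimethyl-1,3-dioxolane-4,5-dicarboxylate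
Product: 3 (4S,5S)-4,5-diethynyl-2,2-dimethyl-1,3-dioxolane, via dialdehyde 2 (not isolated)
Conditions: i-Bu2AlH, CH2Cl2, −78 °C; then MeOH, K2CO3, dimethyl (1-diazo-2-oxopropyl)phosphonate (2.5 equiv), −78 °C to rt
Reagents that add atoms: dimethyl (1-diazo-2-oxopropyl)phosphonate, CC(=O)C(=[N+]=[N-])P(=O)(OC)OC
Why: Low-temperature ester reduction stops at the dialdehyde, which undergoes twofold Seyferth–Gilbert homologation with the Bestmann–Ohira reagent (one equivalent per aldehyde) in the same flask; the trans-dioxolane centres are the thermodynamically preferred ones and should survive the mild base.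

Step 2
Reactants: 3 (4S,5S)-4,5-diethynyl-2,2-dimethyl-1,3-dioxolane
Product: 4 {[(4S,5S)-5-ethynyl-2,2-dimethyl-1,3-dioxolan-4-yl]ethynyl}trimethylsilane
Conditions: n-BuLi (1 equiv), THF, −78 °C; Me3SiCl
Reagents that add atoms: chlorotrimethylsilane, C[Si](C)(C)Cl
Why: Monodeprotonation and C-silylation of one of two equivalent alkynes of the C2-symmetric diyne can give only one mono-product, and unreacted 3 is recycled (acetylide silylation).

Step 3
Reactants: 4 {[(4S,5S)-5-ethynyl-2,2-dimethyl-1,3-dioxolan-4-yl]ethynyl}trimethylsilane; 5 carbon monoxide; 6 2-(trimethylsilyl)ethanol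
Product: 7 TMSE 2-{(4S,5S)-2,2-dimethyl-5-[(trimethylsilyl)ethynyl]-1,3-dioxolan-4-yl}prop-2-enoate
Conditions: Pd(OAc)2 (cat.), 2-(diphenylphosphino)pyridine, MeSO3H (cat.), CO (20 bar), toluene, 50 °C
Reagents that add atoms: none
Why: Markovnikov hydroalkoxycarbonylation of the terminal alkyne under palladium/2-pyridylphosphine catalysis should place the ester carbon (C14) on the internal carbon C10, the silyl-capped alkyne being inert and the acid buffered by the basic ligand.

Step 4
Reactants: 7 TMSE 2-{(4S,5S)-2,2-dimethyl-5-[(trimethylsilyl)ethynyl]-1,3-dioxolan-4-yl}prop-2-enoate; 8 2-methylhexa-1,5-diene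
Product: 9 TMSE (2E)-2-{(4S,5S)-2,2-dimethyl-5-[(trimethylsilyl)ethynyl]-1,3-dioxolan-4-yl}-6-methylhepta-2,6-dienoate
Conditions: second-generation Hoveyda–Grubbs catalyst (10 mol %), 8 (5 equiv), CH2Cl2, 40 °C
Reagents that add atoms: none
Why: Cross-metathesis of the 2-substituted acrylate with the monosubstituted end of 8 should give the trisubstituted enoate with the ester trans to the new chain (the C1=C10 geometry of the target), as is usual for 2-substituted acrylates; the 1,1-disubstituted end of 8 is a spectator.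

Step 5
Reactants: 9 TMSE (2E)-2-{(4S,5S)-2,2-dimethyl-5-[(trimethylsilyl)ethynyl]-1,3-dioxolan-4-yl}-6-methylhepta-2,6-dienoate
Product: 10 TMSE (2E)-2-[(4S,5S)-5-ethynyl-2,2-dimethyl-1,3-dioxolan-4-yl]-6-methylhepta-2,6-dienoate
Conditions: K2CO3 (cat.), MeOH, 0 °C
Reagents that add atoms: none
Why: Methanolysis of the C(sp)–Si bond is fast at 0 °C, where the hindered conjugated TMSE ester should not transesterify (protodesilylation).

Step 6
Reactants: 10 TMSE (2E)-2-[(4S,5S)-5-ethynyl-2,2-dimethyl-1,3-dioxolan-4-yl]-6-methylhepta-2,6-dienoate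
Product: 12 TMSE (2E)-2-[(4S,5S)-2,2-dimethyl-5-(propa-1,2-dien-1-yl)-1,3-dioxolan-4-yl]-6-methylhepta-2,6-dienoate, via propargylic amine 11 (not isolated)
Conditions: (CH2O)n, CuI, Cy2NH, 1,4-dioxane, reflux
Reagents that add atoms: paraformaldehyde (formaldehyde), C=O
Why: Crabbé homologation: copper-mediated Mannich reaction gives amine 11, whose intramolecular hydride transfer (retro-ene) delivers the terminal allene with C13 from formaldehyde; no stereocentre is touched.

Step 7
Reactants: 13 acrolein; 14 benzeneselenol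
Product: 15 3-(phenylselanyl)propanal
Conditions: CH2Cl2, 0 °C
Reagents that add atoms: none
Why: Conjugate addition of the selenol to acrolein gives a saturated aldehyde that carries the later C5 vinyl group in masked form, so that C6 is not allylic when it must serve as electrophile.

Step 8
Reactants: 12 TMSE (2E)-2-[(4S,5S)-2,2-dimethyl-5-(propa-1,2-dien-1-yl)-1,3-dioxolan-4-yl]-6-methylhepta-2,6-dienoate; 15 3-(phenylselanyl)propanal; 16 bis(pinacolato)diboron
Product: 18 TMSE (2E)-2-{(4S,5S)-5-[(3S,4S)-4-hydroxy-6-(phenylselanyl)-2-(Bpin)hex-1-en-3-yl]-2,2-dimethyl-1,3-dioxolan-4-yl}-6-methylhepta-2,6-dienoate, via O-boryl ether 17 (not isolated)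
Conditions: CuCl (5 mol %), (R,R)-Ph-BPE, NaOtBu (10 mol %), THF, 22 °C, slow addition of 15; aq. NH4Cl
Reagents that add atoms: none
Why: Borylcupration of the terminal allene C=C should give a (Z)-2-boryl-allylcopper that adds to 15 through a chair six-membered transition state (copper-catalysed borylative allene–aldehyde coupling), forming C6–C7 with the C6 hydroxyl syn to the dioxolane branch and leaving Bpin on C11, while the chiral bisphosphine sets the face at C7.

Step 9
Reactants: 18 TMSE (2E)-2-{(4S,5S)-5-[(3S,4S)-4-hydroxy-6-(phenylselanyl)-2-(Bpin)hex-1-en-3-yl]-2,2-dimethyl-1,3-dioxolan-4-yl}-6-methylhepta-2,6-dienoate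
Product: 19 TMSE (2E)-2-{(4S,5S)-5-[(3R,4S)-4-(methanesulfonyloxy)-6-(phenylselanyl)-2-(Bpin)hex-1-en-3-yl]-2,2-dimethyl-1,3-dioxolan-4-yl}-6-methylhepta-2,6-dienoate
Conditions: MsCl, Et3N, CH2Cl2, −20 °C
Reagents that add atoms: methanesulfonyl chloride, CS(=O)(=O)Cl
Why: O-Sulfonylation with retention at C6 gives a saturated secondary mesylate that is stable to handling yet open to backside displacement (the C7 descriptor changes only through CIP priorities).

Step 10
Reactants: 19 TMSE (2E)-2-{(4S,5S)-5-[(3R,4S)-4-(methanesulfonyloxy)-6-(phenylselanyl)-2-(Bpin)hex-1-en-3-yl]-2,2-dimethyl-1,3-dioxolan-4-yl}-6-methylhepta-2,6-dienoate; 20 carbon dioxide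
Product: 22 TMSE (2E)-2-{(4S,5S)-2,2-dimethyl-5-[(2R,3S)-4-methylidene-5-oxo-2-[2-(phenylselanyl)ethyl]oxolan-3-yl]-1,3-dioxolan-4-yl}-6-methylhepta-2,6-dienoate, via potassium carboxylate 21 (not isolated)
Conditions: (IPr)CuCl (10 mol %; IPr = 1,3-bis(2,6-diisopropylphenyl)imidazol-2-ylidene), KOtBu (1.1 equiv), CO2 (1 atm), THF, 70 °C
Reagents that add atoms: none
Why: KOtBu turns the alkenyl–Bpin into a borate that hands the C11 alkenyl group to (IPr)Cu–OtBu, CO2 inserts into the Cu–C bond (C11–C12) and salt metathesis releases potassium carboxylate 21, whose oxygen then displaces the C6 mesylate (O–C6); this is a domino of two known reaction types, copper-catalysed carboxylation of alkenylboronic esters with CO2 and carboxylate SN2 lactonisation. The lactone closes in the 5-exo-tet mode, so ring O–C6–C7–C11–C12 is assembled as a formal (3+2) union of the C6–C7–C11 unit with CO2. No new stereocentre is created: C6 is inverted stereospecifically by backside attack, which turns the syn-derived mesylate into the trans-fused (6R,7S) lactone, and C7 is untouched. The step needs carboxylation to outrun any reaction of the alkenylcopper or of base with the mesylate; the CO2 atmosphere should trap the alkenylcopper at once, the alkoxide is tied up on boron, and the unactivated secondary mesylate should react only with the tethered carboxylate through a five-membered transition state. The TMSE ester, acetonide, selenide and remaining alkenes should be inert under these fluoride-free conditions.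

Step 11
Reactants: 22 TMSE (2E)-2-{(4S,5S)-2,2-dimethyl-5-[(2R,3S)-4-methylidene-5-oxo-2-[2-(phenylselanyl)ethyl]oxolan-3-yl]-1,3-dioxolan-4-yl}-6-methylhepta-2,6-dienoate
Product: 24 TMSE (2E)-2-{(4S,5S)-5-[(2R,3S)-2-ethenyl-4-methylidene-5-oxooxolan-3-yl]-2,2-dimethyl-1,3-dioxolan-4-yl}-6-methylhepta-2,6-dienoate, via selenoxide 23 (not isolated)
Conditions: H2O2 (30 %), pyridine, CH2Cl2, 0 °C to rt
Reagents that add atoms: none
Why: Oxidation to the selenoxide and syn-elimination at room temperature can only take a C5 hydrogen and should unveil the C5 vinyl group without touching the methylene lactone (selenoxide elimination).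

Step 12
Reactants: 24 TMSE (2E)-2-{(4S,5S)-5-[(2R,3S)-2-ethenyl-4-methylidene-5-oxooxolan-3-yl]-2,2-dimethyl-1,3-dioxolan-4-yl}-6-methylhepta-2,6-dienoate
Product: 25 TMSE (1(10)E,4Z,6R,7S,8S,9S)-8,9-(isopropylidenedioxy)germacra-1(10),4,11(13)-trien-6,12-olid-14-oate
Conditions: second-generation Grubbs catalyst (15 mol %), toluene (1 mM), 80 °C
Reagents that add atoms: none
Why: Ring-closing metathesis between the C5 vinyl group and the 1,1-disubstituted C4 alkene should close the ten-membered ring as the ring-cis (4Z) trisubstituted olefin, since the trisubstituted enoate cannot compete and the methylene lactone could only close a four-membered ring or a tetrasubstituted alkene.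

Step 13
Reactants: 25 TMSE (1(10)E,4Z,6R,7S,8S,9S)-8,9-(isopropylidenedioxy)germacra-1(10),4,11(13)-trien-6,12-olid-14-oate
Product: 26 TMSE (1(10)E,4Z,6R,7R,8S,9S)-8,9-dihydroxygermacra-1(10),4,11(13)-trien-6,12-olid-14-oate
Conditions: AcOH/H2O (4:1), 40 °C
Reagents that add atoms: none
Why: Mild acetal hydrolysis frees the trans-diol; the 1(10)-alkene is deactivated as an enoate, so transannular cyclisation of the diene should not start (the C7 descriptor changes only through CIP priorities).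

Step 14
Reactants: 26 TMSE (1(10)E,4Z,6R,7R,8S,9S)-8,9-dihydroxygermacra-1(10),4,11(13)-trien-6,12-olid-14-oate; 27 angelic acid [(2Z)-2-methylbut-2-enoic acid]
Product: 29 TMSE (1(10)E,4Z,6R,7S,8S,9S)-8,9-bis{[(2Z)-2-methylbut-2-enoyl]oxy}germacra-1(10),4,11(13)-trien-6,12-olid-14-oate, via mono-angelate 28 (not isolated)
Conditions: 27 (6 equiv), 2,4,6-Cl3C6H2COCl (6 equiv), Et3N (6 equiv), toluene, rt; then 26, 80 °C
Reagents that add atoms: angelic acid (second equivalent of 27, source of the second ester group), C/C=C(/C)C(=O)O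
Why: An excess of the preformed angelic 2,4,6-trichlorobenzoic mixed anhydride (Yamaguchi-type esterification) should acylate the two secondary hydroxyls in turn, one molecule of angelic acid being consumed per ester (the C8 mono-ester 28 is drawn as the intermediate, and the C9 regioisomer would converge on the same product), without Z-to-E isomerisation to tiglate.

Step 15
Reactants: 29 TMSE (1(10)E,4Z,6R,7S,8S,9S)-8,9-bis{[(2Z)-2-methylbut-2-enoyl]oxy}germacra-1(10),4,11(13)-trien-6,12-olid-14-oate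
Product: 30 (1(10)E,4Z,6R,7S,8S,9S)-8,9-bis{[(2Z)-2-methylbut-2-enoyl]oxy}germacra-1(10),4,11(13)-trien-6,12-olid-14-oic acid (CNP0154468.1)
Conditions: (Me2N)3S+ Me3SiF2− (TASF), DMF, 0 °C; aq. NH4Cl
Reagents that add atoms: none
Why: Fluoride attack at silicon fragments the TMSE ester to the carboxylate, ethene and Me3SiF under near-neutral conditions that should spare the angelates, the methylene lactone and the diene.

Compound list
1 | dimethyl (4R,5R)-2,2-dimethyl-1,3-dioxolane-4,5-dicarboxylate (acetonide of dimethyl L-tartrate) | COC(=O)[C@H](OC(C)(C)O1)[C@@H]1C(=O)OC | starting material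
2 | (4R,5R)-2,2-dimethyl-1,3-dioxolane-4,5-dicarbaldehyde | O=C[C@H](OC(C)(C)O1)[C@@H]1C=O | intermediate
3 | (4S,5S)-4,5-diethynyl-2,2-dimethyl-1,3-dioxolane | C#C[C@H](OC(C)(C)O1)[C@@H]1C#C | intermediate
4 | {[(4S,5S)-5-ethynyl-2,2-dimethyl-1,3-dioxolan-4-yl]ethynyl}trimethylsilane | C#C[C@H](OC(C)(C)O1)[C@@H]1C#C[Si](C)(C)C | intermediate
5 | carbon monoxide | [C-]#[O+] | starting material
6 | 2-(trimethylsilyl)ethanol | OCC[Si](C)(C)C | starting material
7 | TMSE 2-{(4S,5S)-2,2-dimethyl-5-[(trimethylsilyl)ethynyl]-1,3-dioxolan-4-yl}prop-2-enoate | C=C(C(=O)OCC[Si](C)(C)C)[C@H](OC(C)(C)O1)[C@@H]1C#C[Si](C)(C)C | intermediate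
8 | 2-methylhexa-1,5-diene | C=C(C)CCC=C | starting material
9 | TMSE (2E)-2-{(4S,5S)-2,2-dimethyl-5-[(trimethylsilyl)ethynyl]-1,3-dioxolan-4-yl}-6-methylhepta-2,6-dienoate | C=C(C)CC/C=C(/C(=O)OCC[Si](C)(C)C)[C@H](OC(C)(C)O1)[C@@H]1C#C[Si](C)(C)C | intermediate
10 | TMSE (2E)-2-[(4S,5S)-5-ethynyl-2,2-dimethyl-1,3-dioxolan-4-yl]-6-methylhepta-2,6-dienoate | C=C(C)CC/C=C(/C(=O)OCC[Si](C)(C)C)[C@H](OC(C)(C)O1)[C@@H]1C#C | intermediate
11 | TMSE (2E)-2-{(4S,5S)-5-[3-(dicyclohexylamino)prop-1-yn-1-yl]-2,2-dimethyl-1,3-dioxolan-4-yl}-6-methylhepta-2,6-dienoate | C=C(C)CC/C=C(/C(=O)OCC[Si](C)(C)C)[C@H](OC(C)(C)O1)[C@@H]1C#CCN(C2CCCCC2)C2CCCCC2 | intermediate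
12 | TMSE (2E)-2-[(4S,5S)-2,2-dimethyl-5-(propa-1,2-dien-1-yl)-1,3-dioxolan-4-yl]-6-methylhepta-2,6-dienoate | C=C(C)CC/C=C(/C(=O)OCC[Si](C)(C)C)[C@H](OC(C)(C)O1)[C@@H]1C=C=C | intermediate
13 | acrolein | C=CC=O | starting material
14 | benzeneselenol | [SeH]c1ccccc1 | starting material
15 | 3-(phenylselanyl)propanal | O=CCC[Se]c1ccccc1 | intermediate
16 | bis(pinacolato)diboron | CC1(C)OB(OC1(C)C)B1OC(C)(C)C(C)(C)O1 | starting material
17 | O-Bpin ether of 18 (C6–O–Bpin, (3S,4S) in the hexenyl unit) | C=C(C)CC/C=C(/C(=O)OCC[Si](C)(C)C)[C@H](OC(C)(C)O1)[C@@H]1[C@@H](C(=C)B2OC(C)(C)C(C)(C)O2)[C@@H](OB3OC(C)(C)C(C)(C)O3)CC[Se]c4ccccc4 | intermediate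
18 | TMSE (2E)-2-{(4S,5S)-5-[(3S,4S)-4-hydroxy-6-(phenylselanyl)-2-(Bpin)hex-1-en-3-yl]-2,2-dimethyl-1,3-dioxolan-4-yl}-6-methylhepta-2,6-dienoate | C=C(C)CC/C=C(/C(=O)OCC[Si](C)(C)C)[C@H](OC(C)(C)O1)[C@@H]1[C@@H](C(=C)B2OC(C)(C)C(C)(C)O2)[C@@H](O)CC[Se]c3ccccc3 | intermediate
19 | TMSE (2E)-2-{(4S,5S)-5-[(3R,4S)-4-(methanesulfonyloxy)-6-(phenylselanyl)-2-(Bpin)hex-1-en-3-yl]-2,2-dimethyl-1,3-dioxolan-4-yl}-6-methylhepta-2,6-dienoate | C=C(C)CC/C=C(/C(=O)OCC[Si](C)(C)C)[C@H](OC(C)(C)O1)[C@@H]1[C@@H](C(=C)B2OC(C)(C)C(C)(C)O2)[C@@H](OS(C)(=O)=O)CC[Se]c3ccccc3 | intermediate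
20 | carbon dioxide | O=C=O | starting material
21 | potassium (3R,4S)-4-(methanesulfonyloxy)-2-methylidene-6-(phenylselanyl)-3-[(4S,5S)-dioxolan-4-yl]hexanoate (dioxolane substituted as in 19) | C=C(C)CC/C=C(/C(=O)OCC[Si](C)(C)C)[C@H](OC(C)(C)O1)[C@@H]1[C@@H](C(=C)C(=O)[O-])[C@@H](OS(C)(=O)=O)CC[Se]c2ccccc2.[K+] | intermediate
22 | TMSE (2E)-2-{(4S,5S)-2,2-dimethyl-5-[(2R,3S)-4-methylidene-5-oxo-2-[2-(phenylselanyl)ethyl]oxolan-3-yl]-1,3-dioxolan-4-yl}-6-methylhepta-2,6-dienoate | C=C(C)CC/C=C(/C(=O)OCC[Si](C)(C)C)[C@H](OC(C)(C)O1)[C@@H]1[C@H]2C(=C)C(=O)O[C@@H]2CC[Se]c3ccccc3 | intermediate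
23 | selenoxide of 22 (2-(phenylseleninyl)ethyl side chain) | C=C(C)CC/C=C(/C(=O)OCC[Si](C)(C)C)[C@H](OC(C)(C)O1)[C@@H]1[C@H]2C(=C)C(=O)O[C@@H]2CC[Se](=O)c3ccccc3 | intermediate
24 | TMSE (2E)-2-{(4S,5S)-5-[(2R,3S)-2-ethenyl-4-methylidene-5-oxooxolan-3-yl]-2,2-dimethyl-1,3-dioxolan-4-yl}-6-methylhepta-2,6-dienoate | C=C(C)CC/C=C(/C(=O)OCC[Si](C)(C)C)[C@H](OC(C)(C)O1)[C@@H]1[C@H]2C(=C)C(=O)O[C@@H]2C=C | intermediate
25 | TMSE (1(10)E,4Z,6R,7S,8S,9S)-8,9-(isopropylidenedioxy)germacra-1(10),4,11(13)-trien-6,12-olid-14-oate | C=C1C(=O)O[C@@H]2/C=C(/C)CC/C=C(/C(=O)OCC[Si](C)(C)C)[C@H](OC(C)(C)O3)[C@@H]3[C@@H]12 | intermediate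
26 | TMSE (1(10)E,4Z,6R,7R,8S,9S)-8,9-dihydroxygermacra-1(10),4,11(13)-trien-6,12-olid-14-oate | C=C1C(=O)O[C@@H]2/C=C(/C)CC/C=C(/C(=O)OCC[Si](C)(C)C)[C@H](O)[C@@H](O)[C@@H]12 | intermediate
27 | angelic acid, (2Z)-2-methylbut-2-enoic acid | C/C=C(/C)C(=O)O | starting material
28 | TMSE (6R,7S,8S,9S)-8-{[(2Z)-2-methylbut-2-enoyl]oxy}-9-hydroxygermacra-1(10)E,4Z,11(13)-trien-6,12-olid-14-oate | C=C1C(=O)O[C@@H]2/C=C(/C)CC/C=C(/C(=O)OCC[Si](C)(C)C)[C@H](O)[C@@H](OC(=O)/C(C)=C\C)[C@@H]12 | intermediate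
29 | TMSE (1(10)E,4Z,6R,7S,8S,9S)-8,9-bis{[(2Z)-2-methylbut-2-enoyl]oxy}germacra-1(10),4,11(13)-trien-6,12-olid-14-oate | C=C1C(=O)O[C@@H]2/C=C(/C)CC/C=C(/C(=O)OCC[Si](C)(C)C)[C@H](OC(=O)/C(C)=C\C)[C@@H](OC(=O)/C(C)=C\C)[C@@H]12 | intermediate
30 | (1(10)E,4Z,6R,7S,8S,9S)-8,9-bis{[(2Z)-2-methylbut-2-enoyl]oxy}germacra-1(10),4,11(13)-trien-6,12-olid-14-oic acid (CNP0154468.1) | C=C1C(=O)O[C@@H]2/C=C(/C)CC/C=C(/C(=O)O)[C@H](OC(=O)/C(C)=C\C)[C@@H](OC(=O)/C(C)=C\C)[C@@H]12 | target

Total step count: 15. Longest linear sequence: 14 steps (steps 1–6 and 8–15); step 7 is a one-step side branch.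

Steps most likely to fail, each with a fallback:

Step 12. Intermolecular metathesis (oligomerisation) may outrun closure of the strained ten-membered ring, which also carries a trans-fused acetonide. The fallback moves the ring closure behind the acylation. Starting from 24, the acetonide is removed (AcOH/H2O) to give the open-chain seco-diol F1, which is acylated with an excess of the angelic mixed anhydride as in step 14 to give the seco-bis-angelate F2. Ring-closing metathesis of the freer F2 (second-generation Grubbs catalyst, high dilution) then returns to the route at 29.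

Step 8. The copper–boryl species may borylate the aldehyde directly, or facial discrimination at C7 relative to the dioxolane centre may be poor. The fallback separates borylation from C–C bond formation. Starting from 12, platinum-catalysed diboration of the terminal allene C=C (Pt(dba)2, PCy3, 16) gives the (Z)-2,3-bis(boryl)alkene F3. Heating F3 with 15 in toluene effects uncatalysed allylboration through the same chair arrangement and returns to the route at 17 and, after work-up, 18.

Step 10. Boron-to-copper transfer at the hindered 1,1-disubstituted alkenylboronate may be slow, so that base-induced loss of the mesylate or protodeboronation intervenes. The fallback forms the same two bonds in two operations without a pre-installed leaving group. Starting from 18, the same copper-catalysed carboxylation with CO2 is run on the free alcohol to give the hydroxy acid F4, kept cold and used at once. Mitsunobu lactonisation (PPh3, diisopropyl azodicarboxylate, THF, 0 °C) then lets the carboxylate displace the activated C6 oxygen with inversion and returns to the route at 22.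

Further compounds
F1 | step 12 | TMSE (2E)-2-{(1S,2S)-2-[(2R,3R)-2-ethenyl-4-methylidene-5-oxooxolan-3-yl]-1,2-dihydroxyethyl}-6-methylhepta-2,6-dienoate (seco-diol) | C=C(C)CC/C=C(/C(=O)OCC[Si](C)(C)C)[C@H](O)[C@@H](O)[C@H]1C(=C)C(=O)O[C@@H]1C=C
F2 | step 12 | TMSE (2E)-2-{(1S,2S)-2-[(2R,3S)-2-ethenyl-4-methylidene-5-oxooxolan-3-yl]-1,2-bis{[(2Z)-2-methylbut-2-enoyl]oxy}ethyl}-6-methylhepta-2,6-dienoate (seco-bis-angelate) | C=C(C)CC/C=C(/C(=O)OCC[Si](C)(C)C)[C@H](OC(=O)/C(C)=C\C)[C@@H](OC(=O)/C(C)=C\C)[C@H]1C(=C)C(=O)O[C@@H]1C=C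
F3 | step 8 | TMSE (2E)-2-{(4S,5S)-5-[(1Z)-2,3-bis(Bpin)prop-1-en-1-yl]-2,2-dimethyl-1,3-dioxolan-4-yl}-6-methylhepta-2,6-dienoate | C=C(C)CC/C=C(/C(=O)OCC[Si](C)(C)C)[C@H](OC(C)(C)O1)[C@@H]1/C=C(/B2OC(C)(C)C(C)(C)O2)CB3OC(C)(C)C(C)(C)O3
F4 | step 10 | (3S,4S)-4-hydroxy-2-methylidene-6-(phenylselanyl)-3-[(4S,5S)-dioxolan-4-yl]hexanoic acid (dioxolane substituted as in 18) | C=C(C)CC/C=C(/C(=O)OCC[Si](C)(C)C)[C@H](OC(C)(C)O1)[C@@H]1[C@@H](C(=C)C(=O)O)[C@@H](O)CC[Se]c2ccccc2
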